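**Strategy.** Ring A (C1–C5, C10; gibberellane numbering) is annulated last onto a BCD tricycle. The key step exploits the 1,5-relationship of O3 and C7 across the C4–C5–C6 edge of rings A/B: both are joined in an allyl enol ether of benzyl acetoacetate (C2–C3–C4, C19). On heating, its Claisen rearrangement forms C4–C5 on the ring B face anti to the C10 tosyloxymethyl group and leaves the C6=C7 methylene. In the same pot the acetoacetate dianion displaces the tosylate (C1–C2), closing the trans-fused ring A. The precursor is a ring B cyclopentene with C10(CH3)(CH2OTs), fused to the bicyclo[3.2.1]octane (rings C/D).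

Key step: step 15

Remark: gibberellane numbering is used throughout (C7 on C6, C18/C19 on C4, C20 on C10, C17 on C16; α is the face of C20); in step 2 the antipode of the Trost ligand that gives the S quaternary carbon is assumed to be used. Abbreviations: TBDPS = tert-butyldiphenylsilyl, Ts = p-toluenesulfonyl, Bn = benzyl.

Step 1
Reactants: 1 tert-butyl acetoacetate; 2 propargyl bromide
Product: 3 tert-butyl 3-oxohept-6-ynoate
Conditions: NaH, THF, 0 °C; n-BuLi, −10 °C; then 2, −10 → 25 °C
Reagents that add atoms: none
Why: Huckin–Weiler dianion alkylation, in which the γ-carbanion is far more nucleophilic than the α-carbon, so the propargyl group goes on the methyl terminus only.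

Step 2
Reactants: 3 tert-butyl 3-oxohept-6-ynoate; 4 isoprene monoxide (racemic)
Product: 5 tert-butyl 2-[(2S)-1-hydroxy-2-methylbut-3-en-2-yl]-3-oxohept-6-ynoate
Conditions: Pd2(dba)3·CHCl3 (1 mol%), DACH-naphthyl Trost ligand (3 mol%), CH2Cl2, 25 °C
Reagents that add atoms: none
Why: Trost asymmetric allylic alkylation run as a dynamic kinetic asymmetric transformation: zerovalent palladium opens the vinyl epoxide to equilibrating π-allyl complexes and the β-keto ester attacks the substituted terminus, so the ligand sets the quaternary carbon (future C10); the β-keto ester carbon is an inconsequential mixture.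

Step 3
Reactants: 5 hydroxy keto ester
Product: 6 tert-butyl 2-[(2S)-1-(tert-butyldiphenylsilyloxy)-2-methylbut-3-en-2-yl]-3-oxohept-6-ynoate
Conditions: TBDPSCl, imidazole, DMF, 25 °C
Reagents that add atoms: tert-butyl(chloro)diphenylsilane, CC(C)(C)[Si](Cl)(c1ccccc1)c1ccccc1
Why: Silylation of the primary alcohol; the bulky silyloxymethyl group later steers the diene in step 5.

Step 4
Reactants: 6 silyl ether
Product: 8 (4R)-4-[(tert-butyldiphenylsilyloxy)methyl]-4-methyl-2-(prop-2-yn-1-yl)cyclopent-2-en-1-one, via keto aldehyde 7 (not isolated)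
Conditions: OsO4 (2 mol%), NaIO4, 2,6-lutidine, dioxane–H2O, 25 °C; then TsOH·H2O (0.2 equiv), PhH, 80 °C
Reagents that add atoms: none
Why: Lemieux–Johnson cleavage of the vinyl group (alkyne untouched) gives the 1,4-keto aldehyde; acid then removes the tert-butyl ester with decarboxylation and drives the intramolecular aldol condensation of C8 onto the non-enolizable aldehyde, for which a five-membered ring is the only option.

Step 5
Reactants: 8 cyclopentenone; 9 buta-1,3-diene
Product: 10 cis-fused hexahydroindenone carrying the 7a-propargyl group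
Conditions: AlBr3/AlMe3 (10:1, 0.8 equiv), 9 (excess), PhMe–CH2Cl2, −10 °C
Reagents that add atoms: none
Why: Lewis acid-promoted Diels–Alder reaction; suprafacial addition gives the cis B/C fusion, and the diene should approach anti to the silyloxymethyl group (syn to the methyl), which sets C8 and C9.

Step 6
Reactants: 10 Diels–Alder adduct
Product: 12 tricyclic BCD ketone with the C16 exocyclic methylene, via vinylstannane 11 (not isolated)
Conditions: Bu3SnH, AIBN (cat.), PhH, 80 °C (slow addition); then HCl (Et2O), CH2Cl2, 0 °C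
Reagents that add atoms: none
Why: Stork-type vinyl radical cyclization: the stannyl radical adds to the alkyne terminus and the vinyl radical closes 5-exo-trig onto C13 of the cyclohexene, forming the bicyclo[3.2.1]octane (C13 is fixed by the bridge); protodestannylation then gives the methylene.

Step 7
Reactants: 12 tricyclic ketone
Product: 13 enol triflate (C5=C6–OTf)
Conditions: KN(SiMe3)2, THF, −78 °C; Comins' reagent, −78 → 0 °C
Reagents that add atoms: N-(5-chloropyridin-2-yl)-N-(trifluoromethylsulfonyl)trifluoromethanesulfonamide, O=S(=O)(N(c1ccc(Cl)cn1)S(=O)(=O)C(F)(F)F)C(F)(F)F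
Why: The ketone can enolize only toward C5 because C8 is quaternary, so O-triflation of the potassium enolate gives one enol triflate.

Step 8
Reactants: 13 enol triflate
Product: 14 16-ketone
Conditions: O3, CH2Cl2, −78 °C; then PPh3
Reagents that add atoms: ozone, [O-][O+]=O
Why: Ozonolysis; the electron-rich 1,1-disubstituted alkene is cleaved much faster than the electron-poor enol triflate.

Step 9
Reactants: 14 16-ketone
Product: 15 tertiary alcohol (16-methyl exo, 16-hydroxyl endo)
Conditions: MeMgBr, THF, −78 → −20 °C
Reagents that add atoms: methylmagnesium bromide, C[Mg]Br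
Why: Grignard addition from the exo face of the bicyclo[3.2.1]octanone (the side of the one-carbon bridge C14, away from the C11 methylene) places methyl exo and hydroxyl endo as in the target; the enol triflate is inert at this temperature.

Step 10
Reactants: 15 enol triflate alcohol; 16 (tributylstannyl)methanol
Product: 17 allylic alcohol (C5=C6–C7H2OH)
Conditions: Pd(PPh3)4 (10 mol%), LiCl, dioxane, 100 °C
Reagents that add atoms: none
Why: Stille coupling with hydroxymethyl transfer from tin (Kosugi–Migita hydroxymethylation) under zerovalent palladium catalysis installs C7 on C6.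

Step 11
Reactants: 18 but-2-ynoic acid; 19 benzyl bromide
Product: 20 benzyl but-2-ynoate
Conditions: K2CO3, DMF, 25 °C
Reagents that add atoms: none
Why: SN2 O-alkylation of the carboxylate.

Step 12
Reactants: 17 allylic alcohol; 20 benzyl but-2-ynoate
Product: 21 benzyl (E)-3-(allyloxy)but-2-enoate enol ether of 17
Conditions: NaH (0.2 equiv), THF, 0 → 25 °C
Reagents that add atoms: none
Why: Alkoxide-catalysed oxa-Michael addition of the primary allylic alcohol to the ynoate (the hindered tertiary alcohol should not compete) gives the β-alkoxy enoate, with the E isomer thermodynamically preferred.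

Step 13
Reactants: 21 silyl-protected enol ether
Product: 22 diol (C1–OH free)
Conditions: TBAF, AcOH, THF, 40 °C
Reagents that add atoms: none
Why: Fluoride cleavage of the silyl ether; buffering protects the enol ether and the benzyl ester.

Step 14
Reactants: 22 diol
Product: 23 tosylate (C1–OTs)
Conditions: TsCl, Et3N, DMAP (cat.), CH2Cl2, 0 → 25 °C
Reagents that add atoms: p-toluenesulfonyl chloride, Cc1ccc(cc1)S(Cl)(=O)=O
Why: Sulfonylation of the primary alcohol; the tertiary C16 alcohol is too hindered to react.

Step 15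
Reactants: 23 tosylate
Product: 25 tetracyclic benzyl β-keto ester (ring A closed; trans A/B), via Claisen product 24 (not isolated)
Conditions: PhMe, 2,6-di-tert-butyl-4-methylpyridine (0.1 equiv), 165 °C (sealed); cool, THF, LiN(iPr)2 (3.3 equiv), −78 °C, then DMPU, → 25 °C
Reagents that add atoms: none
Why: Heating triggers the Claisen [3,3]-sigmatropic rearrangement of the allyl β-(benzyloxycarbonyl)vinyl ether (the O-allyl enol ether of an acetoacetate, as in the original Claisen rearrangement) through a chair transition state, forming C4–C5 and releasing the C3 ketone and the C6=C7 methylene; LiN(iPr)2 then generates the Huckin–Weiler α,γ-dianion, whose γ-carbon C2 displaces the neopentyl tosylate at C1. The sigmatropic step closes no ring in the product; ring A is closed by the alkylation in the 6-(enolendo)-exo-tet mode. C5 is the only stereocentre that must be controlled: the enol ether should reach C5 from the α face, syn to the C20 methyl and anti to the larger tosyloxymethyl group on C10, so that C4 (α) and C1 (β) are trans on ring B and the alkylation can only give the trans A/B fusion. C4 is planar in the dianion and is left as an epimerizable β-keto ester centre that step 16 fixes. The step needs face selectivity in the rearrangement, which rests on the size difference of the two C10 substituents, and C- rather than O-alkylation at C1, which rests on the much higher nucleophilicity of the dianion γ-carbon (the α-carbon could only form a four-membered ring).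

Step 16
Reactants: 25 β-keto ester
Product: 26 C4-methylated keto ester (4β-CH3, 4α-CO2Bn)
Conditions: MeI, K2CO3, acetone, 40 °C
Reagents that add atoms: iodomethane, CI
Why: C-alkylation of the β-keto ester enolate; methyl should enter from the β face, anti to the axial C20 methyl on C10 (the usual course for 3-oxo-4-carboalkoxy systems with an angular methyl), making the ester axial (α) and setting C4.

Step 17
Reactants: 26 methylene keto ester
Product: 27 6-epi primary alcohol (C7 α)
Conditions: 9-BBN, THF, 50 °C; then H2O2, aq. NaOAc, 25 °C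
Reagents that add atoms: hydrogen peroxide, OO
Why: Anti-Markovnikov hydroboration–oxidation of the 1,1-disubstituted alkene (9-BBN should spare the hindered ketone); attack from the β face, since the α face is screened by the axial ester, should give mainly the 6-epi alcohol, which step 18 corrects.

Step 18
Reactants: 27 6-epi alcohol
Product: 29 7-aldehyde with the 6β configuration, via 6-epi aldehyde 28 (not isolated)
Conditions: Dess–Martin periodinane, CH2Cl2, 25 °C; then DBU (3 equiv), 25 °C
Reagents that add atoms: none
Why: Dess–Martin oxidation followed by base epimerization of the enolizable aldehyde to the more stable 6β isomer, in which C7 is trans to the C4–C5 bond and away from the axial ester, so C6 is set under thermodynamic control.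

Step 19
Reactants: 29 keto aldehyde
Product: 30 benzyl ester of the target (3β-OH, 7-OH)
Conditions: potassium tri-sec-butylborohydride, THF, −78 °C
Reagents that add atoms: none
Why: The bulky hydride reduces the aldehyde and should attack the C3 ketone along the equatorial trajectory (axial attack is blocked by the axial hydrogens on C1 and C5), giving the axial 3β-alcohol; the hindered benzyl ester is not reduced.

Step 20
Reactants: 30 benzyl ester
Product: 31 target acid
Conditions: H2 (1 atm), Pd/C, EtOAc, 25 °C
Reagents that add atoms: none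
Why: Hydrogenolysis frees the acid under neutral conditions, avoiding base-induced retro-aldol epimerization of the β-hydroxy acid.

**Compound list**

1 | tert-butyl 3-oxobutanoate (tert-butyl acetoacetate) | CC(=O)CC(=O)OC(C)(C)C | starting material
2 | 3-bromoprop-1-yne (propargyl bromide) | C#CCBr | starting material
3 | tert-butyl 3-oxohept-6-ynoate | C#CCCC(=O)CC(=O)OC(C)(C)C | intermediate
4 | 2-methyl-2-vinyloxirane (isoprene monoxide, racemic) | CC1(C=C)CO1 | starting material
5 | tert-butyl 2-[(2S)-1-hydroxy-2-methylbut-3-en-2-yl]-3-oxohept-6-ynoate (epimers at the keto ester carbon) | C=C[C@](C)(CO)C(C(=O)OC(C)(C)C)C(=O)CCC#C | intermediate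
6 | tert-butyl 2-[(2S)-1-(tert-butyldiphenylsilyloxy)-2-methylbut-3-en-2-yl]-3-oxohept-6-ynoate | C=C[C@](C)(CO[Si](c1ccccc1)(c1ccccc1)C(C)(C)C)C(C(=O)OC(C)(C)C)C(=O)CCC#C | intermediate
7 | tert-butyl 2-[(2S)-1-(tert-butyldiphenylsilyloxy)-2-methyl-3-oxopropan-2-yl]-3-oxohept-6-ynoate | O=C[C@](C)(CO[Si](c1ccccc1)(c1ccccc1)C(C)(C)C)C(C(=O)OC(C)(C)C)C(=O)CCC#C | intermediate
8 | (4R)-4-[(tert-butyldiphenylsilyloxy)methyl]-4-methyl-2-(prop-2-yn-1-yl)cyclopent-2-en-1-one | C[C@@]1(CO[Si](c2ccccc2)(c2ccccc2)C(C)(C)C)CC(=O)C(CC#C)=C1 | intermediate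
9 | buta-1,3-diene | C=CC=C | starting material
10 | cis-fused 3-[(TBDPS-oxy)methyl]-3-methyl-7a-(prop-2-yn-1-yl)-2,3,3a,4,7,7a-hexahydro-1H-inden-1-one; 3a-H, 7a-propargyl and 3-CH2OSi on one face, 3-CH3 on the other | C[C@@]1(CO[Si](c2ccccc2)(c2ccccc2)C(C)(C)C)CC(=O)[C@@]2(CC#C)CC=CC[C@@H]12 | intermediate
11 | tricyclic ketone with an exocyclic (tributylstannyl)methylene on C16 (E/Z mixture) | C[C@@]1(CO[Si](c2ccccc2)(c2ccccc2)C(C)(C)C)CC(=O)[C@@]23C[C@@H](CC[C@@H]12)C(=C[Sn](CCCC)(CCCC)CCCC)C3 | intermediate
12 | tricyclic BCD ketone: C6 ketone, C16 methylene, C10 with α-CH3 and β-CH2OTBDPS, 9-H β | C[C@@]1(CO[Si](c2ccccc2)(c2ccccc2)C(C)(C)C)CC(=O)[C@@]23C[C@@H](CC[C@@H]12)C(=C)C3 | intermediate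
13 | enol triflate of 12 (C5=C6–OTf) | C[C@@]1(CO[Si](c2ccccc2)(c2ccccc2)C(C)(C)C)C=C(OS(=O)(=O)C(F)(F)F)[C@@]23C[C@@H](CC[C@@H]12)C(=C)C3 | intermediate
14 | 16-ketone with the enol triflate retained | C[C@@]1(CO[Si](c2ccccc2)(c2ccccc2)C(C)(C)C)C=C(OS(=O)(=O)C(F)(F)F)[C@@]23C[C@@H](CC[C@@H]12)C(=O)C3 | intermediate
15 | tertiary alcohol: 16-methyl exo, 16-hydroxyl endo, enol triflate retained | C[C@@]1(CO[Si](c2ccccc2)(c2ccccc2)C(C)(C)C)C=C(OS(=O)(=O)C(F)(F)F)[C@@]23C[C@@H](CC[C@@H]12)[C@@](C)(O)C3 | intermediate
16 | (tributylstannyl)methanol | OC[Sn](CCCC)(CCCC)CCCC | starting material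
17 | allylic alcohol: C5=C6–C7H2OH on ring B, C1–OTBDPS, 16-OH | C[C@@]1(CO[Si](c2ccccc2)(c2ccccc2)C(C)(C)C)C=C(CO)[C@@]23C[C@@H](CC[C@@H]12)[C@@](C)(O)C3 | intermediate
18 | but-2-ynoic acid | CC#CC(=O)O | starting material
19 | benzyl bromide | BrCc1ccccc1 | starting material
20 | benzyl but-2-ynoate | CC#CC(=O)OCc1ccccc1 | intermediate
21 | benzyl (E)-3-(C7-oxy)but-2-enoate enol ether of 17 (C1–OTBDPS) | C[C@@]1(CO[Si](c2ccccc2)(c2ccccc2)C(C)(C)C)C=C(CO/C(C)=C/C(=O)OCc2ccccc2)[C@@]23C[C@@H](CC[C@@H]12)[C@@](C)(O)C3 | intermediate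
22 | diol: enol ether 21 with free C1–OH | C[C@@]1(CO)C=C(CO/C(C)=C/C(=O)OCc2ccccc2)[C@@]23C[C@@H](CC[C@@H]12)[C@@](C)(O)C3 | intermediate
23 | tosylate: enol ether with C1–OTs | C[C@@]1(COS(=O)(=O)c2ccc(C)cc2)C=C(CO/C(C)=C/C(=O)OCc2ccccc2)[C@@]23C[C@@H](CC[C@@H]12)[C@@](C)(O)C3 | intermediate
24 | benzyl 2-(C5)-3-oxobutanoate: C4 on the α face of C5 (5-H β), C6=C7H2 methylene, C1–OTs | C[C@@]1(COS(=O)(=O)c2ccc(C)cc2)[C@@H]([C@@H](C(C)=O)C(=O)OCc2ccccc2)C(=C)[C@@]23C[C@@H](CC[C@@H]12)[C@@](C)(O)C3 | intermediate
25 | tetracyclic benzyl 3-oxo-19-oate with 4-H (drawn as the equatorial ester epimer; C4 is epimerizable), trans A/B, C6 methylene | C[C@@]12CCC(=O)[C@H](C(=O)OCc4ccccc4)[C@H]1C(=C)[C@@]13C[C@@H](CC[C@@H]21)[C@@](C)(O)C3 | intermediate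
26 | benzyl 3-oxo-6-methylene ester with 4β-CH3 and 4α-CO2Bn | C[C@@]12CCC(=O)[C@@](C)(C(=O)OCc4ccccc4)[C@H]1C(=C)[C@@]13C[C@@H](CC[C@@H]21)[C@@](C)(O)C3 | intermediate
27 | 6-epi primary alcohol (C7 α), 3-ketone | C[C@@]12CCC(=O)[C@@](C)(C(=O)OCc4ccccc4)[C@H]1[C@@H](CO)[C@@]13C[C@@H](CC[C@@H]21)[C@@](C)(O)C3 | intermediate
28 | 6-epi 7-aldehyde | C[C@@]12CCC(=O)[C@@](C)(C(=O)OCc4ccccc4)[C@H]1[C@@H](C=O)[C@@]13C[C@@H](CC[C@@H]21)[C@@](C)(O)C3 | intermediate
29 | 7-aldehyde with the 6β configuration, 3-ketone | C[C@@]12CCC(=O)[C@@](C)(C(=O)OCc4ccccc4)[C@H]1[C@H](C=O)[C@@]13C[C@@H](CC[C@@H]21)[C@@](C)(O)C3 | intermediate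
30 | benzyl ester of the target (3β-OH axial, 7-OH, 16-OH) | C[C@@]12CC[C@H](O)[C@@](C)(C(=O)OCc4ccccc4)[C@H]1[C@H](CO)[C@@]13C[C@@H](CC[C@@H]21)[C@@](C)(O)C3 | intermediate
31 | CNP0170663.1: 3β,7,16-trihydroxygibberellan-19-oic acid (16-methyl exo, 16-hydroxyl endo) | C[C@@]12CC[C@H](O)[C@@](C)(C(=O)O)[C@H]1[C@H](CO)[C@@]13C[C@@H](CC[C@@H]21)[C@@](C)(O)C3 | target

**Totals.** Total step count: 20. Longest linear sequence: 19 steps (steps 1–10 and 12–20, from tert-butyl acetoacetate; step 11 is a one-step side branch).

**Steps most likely to fail**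

Step 15. The sigmatropic shift may not discriminate well between the two faces of ring B (CH3 against CH2OTs on C10). That would deliver C4 to the β face and end in the cis-fused A/B isomer; the thermal stage may also erode the tosylate. Fallback, setting out from 21: the rearrangement is run one stage earlier on the silyl ether (PhMe, 165 °C), where the much larger silyloxymethyl group shields the β face, to give the benzyl 3-oxobutanoate silyl ether F1. TBAF/AcOH then frees the keto alcohol F2, which may rest as its cyclic hemiketal. TsCl/Et3N/DMAP converts F2 into 24, which is isolated and cyclized with LiN(iPr)2 as in the second stage of step 15, coming back to the route at 25.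

Step 5. The cycloaddition may not take place because the enone is α-substituted and flanked by a quaternary carbon, or the strong Lewis acid may attack the alkyne or the silyl ether first. Fallback, setting out from 8: the more reactive 2-(trimethylsilyloxy)buta-1,3-diene (PhMe, 110 °C, or Me2AlCl, −40 °C) should give the silyl enol ether adduct F3, with the siloxy carbon para to the acyl-bearing C8 and the same facial course. (Ph3P)AuCl/AgBF4 in CH2Cl2–MeOH then closes ring D by 5-exo-dig attack of the enol ether carbon C13 on the alkyne, giving the 6,12-diketone F4 with the C16 methylene in place. The less hindered C12 ketone is converted into the tosylhydrazone F5 (TsNHNH2, EtOH) and reduced to the methylene (catecholborane, then NaOAc·3H2O). This comes back to the route at 12 and makes step 6 unnecessary.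

Step 17. Hydroboration of the hindered methylene with 9-BBN may stall, or the 6-epi primary alcohol, which lies next to the axial benzyl ester, may close to a δ-lactone before it can be oxidized. Fallback, setting out from 26: epoxidation on the open β face with dimethyldioxirane (acetone, 0 °C) gives the spiro-epoxide F6. MgBr2·OEt2 (CH2Cl2, 0 °C) then induces the Meinwald rearrangement (1,2-hydride shift from C7 to C6) to the C7 aldehyde, which is equilibrated with DBU as in step 18, coming back to the route at 29. No free C7 alcohol is ever present beside the ester.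

Further compounds
F1 | step 15 | benzyl 2-(C5)-3-oxobutanoate Claisen product with C1–OTBDPS | C[C@@]1(CO[Si](c2ccccc2)(c2ccccc2)C(C)(C)C)[C@@H]([C@@H](C(C)=O)C(=O)OCc2ccccc2)C(=C)[C@@]23C[C@@H](CC[C@@H]12)[C@@](C)(O)C3
F2 | step 15 | keto alcohol: Claisen product with free C1–OH | C[C@@]1(CO)[C@@H]([C@@H](C(C)=O)C(=O)OCc2ccccc2)C(=C)[C@@]23C[C@@H](CC[C@@H]12)[C@@](C)(O)C3
F3 | step 5 | cis-fused Diels–Alder adduct with a C12 trimethylsilyl enol ether (C12=C13) | C[C@@]1(CO[Si](c2ccccc2)(c2ccccc2)C(C)(C)C)CC(=O)[C@@]2(CC#C)CC=C(O[Si](C)(C)C)C[C@@H]12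
F4 | step 5 | tricyclic 6,12-diketone with the C16 methylene | C[C@@]1(CO[Si](c2ccccc2)(c2ccccc2)C(C)(C)C)CC(=O)[C@@]23C[C@@H](C(=O)C[C@@H]12)C(=C)C3
F5 | step 5 | C12 tosylhydrazone of F4 | C[C@@]1(CO[Si](c2ccccc2)(c2ccccc2)C(C)(C)C)CC(=O)[C@@]23C[C@@H](C(=NNS(=O)(=O)c4ccc(C)cc4)C[C@@H]12)C(=C)C3
F6 | step 17 | C6/C7 spiro-epoxide of 26 (oxygen on the β face) | C[C@@]12CCC(=O)[C@@](C)(C(=O)OCc4ccccc4)[C@H]1[C@@]5(CO5)[C@@]13C[C@@H](CC[C@@H]21)[C@@](C)(O)C3
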